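The flask held 0.050 M of starting material against 5.0 µM of enzyme, and the question was how the rate of making product, at 50% conversion, moves with the charge of enzyme.

| setting | theta | flask |
|---|---|---|
| starting material | 0.050 M | 0.050 M |
| enzyme | 10 µM | 5.0 µM |
| remark | run made earlier |  |

theta run (percent of the starting material charged)

| time / s | product / % | starting material / % |
|---|---|---|
| 10.0 | 15.5 | 44.5 |
| 15.0 | 20.0 | 33.3 |
| 20.0 | 22.9 | 26.2 |
| 30.0 | 27.2 | 17.6 |
| 50.0 | 32.2 | 9.0 |
| 80.0 | 36.8 | 3.6 |
| 120 | 40.0 | 1.3 |

(each reading ± 0.3 percentage points)

1. factor on the rate of making product when 50% of the starting material are converted if enzyme is charged twice over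
2. factor on the rate when 50% of the starting material are converted if enzyme is charged at 25 µM instead

- no earlier run changes the charge of enzyme; that part of a forecast is a guess

I built the flask up one process at a time. First I took the main step alone: enzyme turns starting material into product and comes back. I assumed that each enzyme works like any other at a given [starting material], so the rate follows the charge. For 25 µM against 5.0 µM the charges stand at 5.00, and this number, new charge over old charge, is the proportional factor. It served as the zero of my scale, and for a doubled charge it is 2.

Then I added what the earlier run showed. At 120 s in that run, starting material and product summed to 41.3% of the charge, so 58.7% had gone by a route that gave no product. This route changes when 50% conversion is reached, but not [starting material] at that moment, which is 25.0 mM at each charge of enzyme. So in my reckoning the factor stayed where it was.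

The rest could not be read, since no earlier run changed the enzyme. If something took enzyme out of work more strongly at a higher charge, the factor stood below the proportional one, but I could give that no size. The forecast stood on the zero of the scale, 2 and 5, with the words “That is a guess, because enzyme was never varied”.

The simulation gives 1.61 for the doubled charge and 2.78 at 25 µM.

    2 enzyme ⇌ resting dimer (K = 2.30 × 10⁵ L mol⁻¹, k = 5300 L mol⁻¹ s⁻¹)
    2 starting material → homo dimer (k = 0.890 L mol⁻¹ s⁻¹)
    starting material + enzyme → product + enzyme, rate k3*[starting material]*[enzyme]/(1 + ([starting material]/Km3) + ([product]/Kp3)) (20.0 mM, 0.0650 M, k = 9100 L mol⁻¹ s⁻¹)

By 2.00 min, later than the 0.153 min at which it stood at 50% conversion, the flask with 5.0 µM held 47.7% of its catalyst as enzyme and 52.3% as resting dimer, a form outside the working round. Held against the proportional factor, the factor at 25 µM came to 0.556 of 5.00, a smaller share than the factor for the doubled charge, which came to 0.805 of 2.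

The data stem from a simulated flask for an exercise, and the scatter is random.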